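**Compound numbering used throughout:** 1 diisopropyl squarate; 2 phenyllithium; 3 squarate carbinol (not isolated); 4 phenyl semisquarate; 5 4'-methoxyacetophenone; 6 trisyl hydrazide; 7 trisylhydrazone; 8 vinyllithium (not isolated); 9 4-alkenyl-4-hydroxycyclobutenone; 10 4-methoxymandelic acid; 11 dienylketene (not isolated); 12 hydroquinone (not isolated); 13 protected leuco lactone; 14 leuco-peniophorin; 15 peniophorin. Ring positions use the benzofuran numbering of 15: O1, C2(=O), C3, C3a, C4, C5, C6, C7, C7a. Ring A is the lactone ring and ring B the carbocycle.

## Analysis of the target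

Peniophorin 15 is a benzofuran-2,6-dione in which the five-membered lactone ring A (O1–C2–C3–C3a–C7a) is fused to the fully substituted six-membered carbocyclic ring B (C3a, C4, C5, C6, C7, C7a). The bicycle is held at the quinone-methide oxidation level (C3=C3a, C4=C5, C7=C7a, C6=O), with 4-hydroxyphenyl groups on C3 and C4, a hydroxyl on C5, a phenyl on C7 and the lactone oxygen on C7a. There is no stereocentre, so the problem is one of regiochemistry and oxidation level only. The hard point is that the aryl groups on C4 and C7 differ only by a remote para-hydroxyl, so any route through a terphenylquinone-type intermediate cannot tell the two ends of ring B apart. The aryl groups on C3 and C4 are also crowded against each other, which makes the C3–C3a bond hard to form. The quinone methide, the lactone and the free phenols are sensitive to base, nucleophiles and oxidants, and the reduced form of the chromophore is air-sensitive. The feature that the route exploits is the four-carbon run C5–C6–C7–C7a of ring B carrying O, O, phenyl, O: this is the pattern of a squaric ester in which one oxygen has been replaced by phenyl, and the remaining ring carbons C4 and C3a are the two carbons of a 1-arylvinyl group.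

## Retrosynthetic reasoning

**15 ⇒ 14.** The C3=C3a/C6=O quinone methide is taken back to the C3–H, C6–OH leuco lactone 14. No skeletal bond is cut. The forward reaction is a two-electron oxidation of the catechol unit of 14, which also erases the C3 stereocentre, so the sensitive chromophore appears only in the last step.

**14 ⇒ 13.** Three O–alkyl bonds are cut: the two aryl methyl ether bonds and the C6 isopropyl ether bond. One Lewis-acid dealkylation has to unveil all three oxygens and leave the lactone of 13 closed.

**13 ⇒ 12 + 10.** The C3–C3a bond and the O1–C2 bond are cut. This removes the whole of ring A and leaves the hydroquinone 12, which has exactly one unsubstituted ring carbon (C3a) sitting ortho to the C7a hydroxyl. The forward reaction is a Friedel–Crafts alkylation with the mandelic acid 10 followed by lactonization. The site is fixed because no other position of ring B is free.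

**12 ⇒ 9 by way of 11.** This is the key disconnection. The C7a–C3a bond of the arene is cut and the C7a–C5 bond of a four-membered ring is restored, so the pentasubstituted benzene ring of 12 becomes the cyclobutenone 9. Cutting here solves the regiochemical problem by connectivity: phenyl ends up beside the former ketene carbon (C7a), isopropoxy beside the former carbinol carbon (C5), and the 4-methoxyphenyl group on C4. The forward reaction is electrocyclic opening of 9 to the dienylketene 11, then 6π closure and tautomerization.

**9 ⇒ 4 + 8.** The C5–C4 bond is cut. The forward reaction is a 1,2-addition of the vinyllithium 8 to the dione 4. It must pick the carbonyl next to the isopropoxy-bearing carbon, which is the more electrophilic one because the other carbonyl of 4 is part of a vinylogous ester.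

**8 ⇒ 7 ⇒ 5 + 6.** The C–Li bond of 8 is traced to the ketone carbon of 5 through the hydrazone 7, which is the condensation product of 5 and 6. In this way 8 is generated in the flask from a stable, crystalline precursor and no halogenated precursor has to be made or stored.

**4 ⇒ 1 + 2.** The C7–phenyl bond is cut. Addition of 2 to the symmetrical squarate 1, followed by acid-induced collapse of carbinol 3 with loss of one of its two isopropoxy groups, gives 4 with the two carbonyls electronically differentiated.

## Alternatives that were turned down

**Alternative 1:** the textbook, biomimetic disconnection of C3=C3a and O1–C2. The forward key step is a Perkin-type condensation of the terphenylquinone 2,5-dihydroxy-3-(4-hydroxyphenyl)-6-phenylcyclohexa-2,5-diene-1,4-dione A1 with 4-hydroxyphenylacetic acid A2 under dehydrating conditions. It was turned down because A1 is a tautomeric 2,5-dihydroxyquinone whose two carbonyl/hydroxyl pairs differ only by a para-hydroxyl several bonds away, so A2 is expected to condense at either pair without bias. This would give 15 together with its isomer 5-hydroxy-3,7-bis(4-hydroxyphenyl)-4-phenylbenzofuran-2,6-dione A3. Since A3 differs from 15 only in which aryl group sits at C4 and which at C7, the two should be very hard to separate. A second condensation of A2 at the remaining pair is also possible, and A1 itself needs an unsymmetrical multi-step synthesis.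

**Alternative 2:** disconnection of the two aryl–ring bonds at C4 and C7. The forward key steps are two successive Suzuki couplings of two different arylboron reagents with 4,7-dibromo-5,6-dimethoxy-3-(4-methoxyphenyl)benzofuran-2(3H)-one A4. It was turned down because the two bromides of A4 are electronically and sterically almost equivalent, so site-selective installation of two different aryl groups has no structural handle. Both sites are flanked on two sides, the C3 proton of the lactone is acidic under the basic coupling conditions, and building the hexasubstituted A4 by stepwise arene substitution costs more steps than the whole route below.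

**Alternative 3:** disconnection of ring B into a four-carbon diene and a two-carbon alkyne. The forward key step is a Diels–Alder reaction of the cyclopentadienone 3,4-dimethoxy-2-(4-methoxyphenyl)-5-phenylcyclopenta-2,4-dien-1-one A5 with the ynol ether methyl 4-isopropoxy-2-(4-methoxyphenyl)but-3-ynoate A6, followed by loss of the bridging carbonyl. This would give the arene methyl 2-[2-isopropoxy-4,5-dimethoxy-6-(4-methoxyphenyl)-3-phenylphenyl]-2-(4-methoxyphenyl)acetate A7. It was turned down because the two diene termini of A5 again differ only by a remote methoxy group, so A6 would add in both orientations and A7 would come mixed with its regioisomer. In addition, an electron-rich diene and an electron-rich ynol ether are electronically mismatched, and A6 is a sensitive compound that needs its own synthesis.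

Key step: step 4

Remark: 15 has no stereocentre; 3, 9, 10, 13 and 14 are racemates, and the C3 stereocentre of 13 and 14 is removed in step 6.

## Route

Step 1
Reactants: 1 diisopropyl squarate (3,4-diisopropoxycyclobut-3-ene-1,2-dione); 2 phenyllithium
Product: 4 3-isopropoxy-4-phenylcyclobut-3-ene-1,2-dione, via carbinol 3 (not isolated)
Conditions: PhLi, THF, −78 °C; then (CF3CO)2O, −78 °C; then H2O
Reagents that add atoms: water, O
Why: 1,2-addition of an organolithium to a dialkyl squarate gives carbinol 3; trifluoroacetylation ionizes the carbinol, and hydrolysis of the resulting oxocarbenium ion with loss of isopropanol gives the semisquarate (known squarate-to-cyclobutenedione transposition).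

Step 2
Reactants: 5 4'-methoxyacetophenone; 6 2,4,6-triisopropylbenzenesulfonohydrazide
Product: 7 (E)-4'-methoxyacetophenone 2,4,6-triisopropylbenzenesulfonylhydrazone
Conditions: MeOH, HCl (cat.), rt
Reagents that add atoms: none
Why: Acid-catalysed hydrazone condensation; the E isomer (sulfonamide syn to methyl) is expected and is the one needed for deprotonation at the methyl group.

Step 3
Reactants: 7 (E)-4'-methoxyacetophenone 2,4,6-triisopropylbenzenesulfonylhydrazone; 4 3-isopropoxy-4-phenylcyclobut-3-ene-1,2-dione
Product: 9 4-hydroxy-3-isopropoxy-4-[1-(4-methoxyphenyl)ethenyl]-2-phenylcyclobut-2-en-1-one (racemic), via vinyllithium 8 (not isolated)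
Conditions: 7, n-BuLi (2.0 equiv), THF, −78 to 0 °C; then 4, −78 °C; then H2O
Reagents that add atoms: none
Why: Shapiro reaction of the trisylhydrazone dianion gives vinyllithium 8 with loss of sulfinate and N2; 8 should add 1,2 to the carbonyl of 4 next to the isopropoxy-bearing carbon, since the other carbonyl is deactivated as a vinylogous ester (known regiochemistry for 3-alkoxycyclobutenediones).

Step 4
Reactants: 9 4-hydroxy-3-isopropoxy-4-[1-(4-methoxyphenyl)ethenyl]-2-phenylcyclobut-2-en-1-one; 10 4-methoxymandelic acid (racemic)
Product: 13 5-hydroxy-6-isopropoxy-3,4-bis(4-methoxyphenyl)-7-phenylbenzofuran-2(3H)-one (racemic), via dienylketene 11 (not isolated), via hydroquinone 12 (not isolated)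
Conditions: PhMe (degassed), 110 °C, Ar; then 10, TsOH·H2O (cat.), Dean–Stark, 110 °C
Reagents that add atoms: none
Why: Heating 9 cleaves the C7a–C5 bond by conrotatory 4π electrocyclic ring opening in which the hydroxyl rotates outward and the arylvinyl group inward, giving the (Z)-dienylketene 11 with the ketene carbon and the vinyl terminus on the same side. Thermal 6π electrocyclization of 11 forms the C7a–C3a bond and closes the six-membered ring B, and tautomerization of the resulting cyclohexadienone gives hydroquinone 12; the closest known reaction type is the thermal ring expansion of 4-alkenyl-4-hydroxycyclobutenones to hydroquinones (Moore-type rearrangement). The substitution pattern of 12 follows from the connectivity of 9 alone: phenyl next to the former ketene carbon C7a, isopropoxy next to the former carbinol carbon C5, the aryl group on C4. After 10 and acid are added to the same flask, the 4-methoxybenzylic cation from 10 should alkylate C3a, the only unsubstituted ring carbon, which is ortho to the C7a hydroxyl and para to the isopropoxy group; the C7a hydroxyl then closes the five-membered lactone ring A by 5-exo-trig acyl substitution (Friedel–Crafts hydroxyalkylation–lactonization of a phenol with a mandelic acid). Only the C7a hydroxyl is ortho to the new side chain, so one lactone can form, and the C5 hydroxyl can at most be esterified reversibly. The new stereocentre C3 has no controlling element, is formed as a racemate and is removed in step 6. The step needs chemoselectivity between the hydroquinone ring and the anisyl rings in the alkylation; the doubly oxygen-activated C3a and the irreversible lactonization should drain the reversible benzylation toward 13. Acid is added only after 9 is consumed, and air is excluded so that 12 is not oxidized to its quinone before alkylation.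

Step 5
Reactants: 13 5-hydroxy-6-isopropoxy-3,4-bis(4-methoxyphenyl)-7-phenylbenzofuran-2(3H)-one
Product: 14 5,6-dihydroxy-3,4-bis(4-hydroxyphenyl)-7-phenylbenzofuran-2(3H)-one (racemic)
Conditions: BBr3 (excess), CH2Cl2, −78 °C to rt, Ar; then H2O
Reagents that add atoms: none
Why: Lewis-acid cleavage of aryl alkyl ethers by BBr3 should remove both methyl groups and the isopropyl group; aryl lactones normally survive these conditions, and a ring-opened hydroxy acid would reclose on acidic work-up.

Step 6
Reactants: 14 5,6-dihydroxy-3,4-bis(4-hydroxyphenyl)-7-phenylbenzofuran-2(3H)-one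
Product: 15 peniophorin (5-hydroxy-3,4-bis(4-hydroxyphenyl)-7-phenylbenzofuran-2,6-dione)
Conditions: DDQ (1.0 equiv), THF, 0 °C to rt
Reagents that add atoms: none
Why: Two-electron dehydrogenation of the catechol by a quinone oxidant; the resulting ortho-quinone should tautomerize by shift of the C3–H, which is vinylogously alpha to the C5 carbonyl through C3a=C4, to the quinone methide that is conjugated with the lactone carbonyl and the C3 aryl group.

## Compound list

1 | diisopropyl squarate (3,4-diisopropoxycyclobut-3-ene-1,2-dione) | CC(C)OC1=C(OC(C)C)C(=O)C1=O | starting material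
2 | phenyllithium | [Li]c1ccccc1 | starting material
3 | 4-hydroxy-2,3-diisopropoxy-4-phenylcyclobut-2-en-1-one (racemic) | CC(C)OC1=C(OC(C)C)C(O)(c2ccccc2)C1=O | intermediate
4 | 3-isopropoxy-4-phenylcyclobut-3-ene-1,2-dione | CC(C)OC1=C(c2ccccc2)C(=O)C1=O | intermediate
5 | 4'-methoxyacetophenone | CC(=O)c1ccc(OC)cc1 | starting material
6 | 2,4,6-triisopropylbenzenesulfonohydrazide | CC(C)c1cc(C(C)C)c(S(=O)(=O)NN)c(C(C)C)c1 | starting material
7 | (E)-4'-methoxyacetophenone 2,4,6-triisopropylbenzenesulfonylhydrazone | COc1ccc(/C(C)=N/NS(=O)(=O)c2c(C(C)C)cc(C(C)C)cc2C(C)C)cc1 | intermediate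
8 | 1-(4-methoxyphenyl)ethenyllithium | [Li]C(=C)c1ccc(OC)cc1 | intermediate
9 | 4-hydroxy-3-isopropoxy-4-[1-(4-methoxyphenyl)ethenyl]-2-phenylcyclobut-2-en-1-one (racemic) | C=C(c1ccc(OC)cc1)C1(O)C(OC(C)C)=C(c2ccccc2)C1=O | intermediate
10 | 4-methoxymandelic acid (racemic) | COc1ccc(C(O)C(=O)O)cc1 | starting material
11 | (3Z)-4-hydroxy-3-isopropoxy-5-(4-methoxyphenyl)-2-phenylhexa-1,3,5-trien-1-one | O=C=C(c1ccccc1)/C(OC(C)C)=C(/O)C(=C)c1ccc(OC)cc1 | intermediate
12 | 3-isopropoxy-5-(4-methoxyphenyl)-2-phenylbenzene-1,4-diol | Oc1cc(-c2ccc(OC)cc2)c(O)c(OC(C)C)c1-c1ccccc1 | intermediate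
13 | 5-hydroxy-6-isopropoxy-3,4-bis(4-methoxyphenyl)-7-phenylbenzofuran-2(3H)-one (racemic) | O=C1Oc2c(-c3ccccc3)c(OC(C)C)c(O)c(-c3ccc(OC)cc3)c2C1c1ccc(OC)cc1 | intermediate
14 | 5,6-dihydroxy-3,4-bis(4-hydroxyphenyl)-7-phenylbenzofuran-2(3H)-one (racemic) | O=C1Oc2c(-c3ccccc3)c(O)c(O)c(-c3ccc(O)cc3)c2C1c1ccc(O)cc1 | intermediate
15 | peniophorin (5-hydroxy-3,4-bis(4-hydroxyphenyl)-7-phenylbenzofuran-2,6-dione) | O=C1OC2=C(c3ccccc3)C(=O)C(O)=C(c3ccc(O)cc3)C2=C1c1ccc(O)cc1 | target

## Step count and risk

Total step count: 6. Longest linear sequence: 5 steps (step 1 or step 2, then steps 3, 4, 5, 6).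

**Step 4 (key step).** The ring expansion itself has close precedent. The process most likely to fail is the alkylation half: benzylation of the hindered C3a position, flanked by the C4 aryl group, may be slow enough that the cation from 10 alkylates an anisyl ring, esterifies the C5 hydroxyl, or self-condenses. Two lesser risks are inward rotation of the hydroxyl during ring opening, which would lead to intramolecular ketene trapping, and adventitious oxidation of 12.

The fallback reverses the polarity so that the ring carbon is the electrophile. It sets out from 12, made by thermolysis of 9 alone, and returns at 13. 12 would be oxidized with Ag2O to the quinone 3-isopropoxy-5-(4-methoxyphenyl)-2-phenylcyclohexa-2,5-diene-1,4-dione F1, whose only unsubstituted carbon is the one open Michael position. Mukaiyama–Michael addition of the silyl ketene acetal [1-methoxy-2-(4-methoxyphenyl)ethenyl]oxy(trimethyl)silane F2 (from methyl 4-methoxyphenylacetate, LiN(iPr)2 and Me3SiCl) would give, after desilylation, the hydroquinone ester methyl 2-[2,5-dihydroxy-4-isopropoxy-6-(4-methoxyphenyl)-3-phenylphenyl]-2-(4-methoxyphenyl)acetate F3. Acid-catalysed lactonization of F3 onto the ortho hydroxyl gives 13.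

**Step 3.** Incomplete collapse of the hydrazone dianion or protonation of 8 by the solvent would leave butyllithium or too little nucleophile. Residual butyllithium would add to 4, and some attack at the vinylogous-ester carbonyl cannot be excluded.

The fallback generates the same nucleophile by halogen–metal exchange. It sets out from 5 and returns at 8. 5 would be converted with (PhO)3P/Br2 and Et3N into the vinyl bromide 1-(1-bromoethenyl)-4-methoxybenzene F4, and bromine–lithium exchange with t-BuLi (2 equiv, Et2O, −78 °C) would give 8 free of sulfinate and excess alkyllithium, ready for addition to 4.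

**Step 5.** The isopropyl cation released may be transferred to the electron-rich rings (Friedel–Crafts re-alkylation). Dealkylation may stop part-way, and the tetraphenol may undergo uncontrolled air oxidation during work-up.

The fallback separates the dealkylations and moves the oxidation forward. It sets out from 13 and returns at 15. BCl3 at −78 °C would remove only the isopropyl group (assisted by the neighbouring hydroxyl, with chloride capturing the cation), giving 5,6-dihydroxy-3,4-bis(4-methoxyphenyl)-7-phenylbenzofuran-2(3H)-one F5. Oxidation with DDQ would give the air-stable quinone methide 5-hydroxy-3,4-bis(4-methoxyphenyl)-7-phenylbenzofuran-2,6-dione F6. Cleavage of the two remaining methyl ethers with BBr3 would then deliver 15.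

**Step 6.** A high-potential quinone may over-oxidize the 4-hydroxyphenyl groups, by extended quinone-methide formation or phenolic coupling, or the ortho-quinone may be trapped before it tautomerizes.

The fallback replaces the chemical oxidant by controlled-potential anodic oxidation of 14 (divided cell, carbon anode, buffered MeCN/H2O), held at the potential of the catechol couple, which lies well below that of the isolated phenols. It sets out from 14 and returns at 15 and makes no new compound.

## Further compounds

F1 | step 4 | 3-isopropoxy-5-(4-methoxyphenyl)-2-phenylcyclohexa-2,5-diene-1,4-dione | O=C1C=C(c2ccc(OC)cc2)C(=O)C(OC(C)C)=C1c1ccccc1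
F2 | step 4 | [1-methoxy-2-(4-methoxyphenyl)ethenyl]oxy(trimethyl)silane | COC(O[Si](C)(C)C)=Cc1ccc(OC)cc1
F3 | step 4 | methyl 2-[2,5-dihydroxy-4-isopropoxy-6-(4-methoxyphenyl)-3-phenylphenyl]-2-(4-methoxyphenyl)acetate | COC(=O)C(c1ccc(OC)cc1)c1c(O)c(-c2ccccc2)c(OC(C)C)c(O)c1-c1ccc(OC)cc1
F4 | step 3 | 1-(1-bromoethenyl)-4-methoxybenzene | C=C(Br)c1ccc(OC)cc1
F5 | step 5 | 5,6-dihydroxy-3,4-bis(4-methoxyphenyl)-7-phenylbenzofuran-2(3H)-one | O=C1Oc2c(-c3ccccc3)c(O)c(O)c(-c3ccc(OC)cc3)c2C1c1ccc(OC)cc1
F6 | step 5 | 5-hydroxy-3,4-bis(4-methoxyphenyl)-7-phenylbenzofuran-2,6-dione | O=C1OC2=C(c3ccccc3)C(=O)C(O)=C(c3ccc(OC)cc3)C2=C1c1ccc(OC)cc1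
F0 | step 6 | none | none
A1 | alternative 1 | 2,5-dihydroxy-3-(4-hydroxyphenyl)-6-phenylcyclohexa-2,5-diene-1,4-dione | O=C1C(O)=C(c2ccc(O)cc2)C(=O)C(O)=C1c1ccccc1
A2 | alternative 1 | 4-hydroxyphenylacetic acid | O=C(O)Cc1ccc(O)cc1
A3 | alternative 1 | 5-hydroxy-3,7-bis(4-hydroxyphenyl)-4-phenylbenzofuran-2,6-dione | O=C1OC2=C(c3ccc(O)cc3)C(=O)C(O)=C(c3ccccc3)C2=C1c1ccc(O)cc1
A4 | alternative 2 | 4,7-dibromo-5,6-dimethoxy-3-(4-methoxyphenyl)benzofuran-2(3H)-one | O=C1Oc2c(Br)c(OC)c(OC)c(Br)c2C1c1ccc(OC)cc1
A5 | alternative 3 | 3,4-dimethoxy-2-(4-methoxyphenyl)-5-phenylcyclopenta-2,4-dien-1-one | O=C1C(c2ccccc2)=C(OC)C(OC)=C1c1ccc(OC)cc1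
A6 | alternative 3 | methyl 4-isopropoxy-2-(4-methoxyphenyl)but-3-ynoate | COC(=O)C(C#COC(C)C)c1ccc(OC)cc1
A7 | alternative 3 | methyl 2-[2-isopropoxy-4,5-dimethoxy-6-(4-methoxyphenyl)-3-phenylphenyl]-2-(4-methoxyphenyl)acetate | COC(=O)C(c1ccc(OC)cc1)c1c(OC(C)C)c(-c2ccccc2)c(OC)c(OC)c1-c1ccc(OC)cc1
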